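**Retrosynthetic overview**

1. Target 10 ⇒ acyclic octa-1,7-diene 9 by ring-closing metathesis across C3=C4; the only ring (the cyclohexene) is formed last, with all four esters already in place.
2. 9 ⇒ ketone 8 + bromide 7 by cutting C1–C2: a γ-acetoxyallylindium (an α-acetoxyallyl anion, i.e. acrolein with its carbonyl carbon made nucleophilic) adds to the C1 ketone and sets C1 and C2 together.
3. 8 ⇒ 6-iodofuranoside 5 by zinc-mediated ring fragmentation; C7, C1, C6, C5, C4 are C1–C5 of D-fructose, which supplies both benzoate stereocentres.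
4. 5 ⇒ D-fructose (glycosidation, 6-iodination, 1-O-acetylation/3,4-di-O-benzoylation); 7 ⇒ acrolein + acetyl bromide.

Numbering used for the target: C1 = carbinol carbon bearing CH2OAc (C7), C2 = CHOAc, C3=C4, C5 and C6 = CHOBz; the target is (1R,2S,5R,6S).

Assumption: sugars 2–5 are carried as α/β anomeric mixtures (their SMILES leave only the anomeric carbon undefined) and 7 as an E/Z mixture, because both elements are erased in step 5.

**Step 1**
Reactants: 1 D-fructose
Product: 2 methyl D-fructofuranoside (α/β mixture)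
Conditions: MeOH, H2SO4 (cat.), 20 °C, 45 min; NaHCO3 quench; SiO2
Reagents that add atoms: methanol, CO
Why: Kinetically controlled Fischer glycosidation gives the five-membered glycosides first and is stopped before equilibration to the pyranoside; C3–C5 are untouched and the anomeric mixture does not matter because this carbon becomes the ketone in step 5.

**Step 2**
Reactants: 2 methyl D-fructofuranoside
Product: 3 methyl 6-deoxy-6-iodo-D-fructofuranoside
Conditions: PPh3, I2, imidazole, THF, 0 → 50 °C
Reagents that add atoms: iodine, II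
Why: Garegg–Samuelsson (Appel-type) iodination, in which only the primary 6-oxyphosphonium undergoes SN2 displacement by iodide while the neopentyl-like C1 position next to the ketal carbon does not; no stereocentre is touched.

**Step 3**
Reactants: 3 methyl 6-deoxy-6-iodo-D-fructofuranoside
Product: 5 methyl 1-O-acetyl-3,4-di-O-benzoyl-6-deoxy-6-iodo-D-fructofuranoside, via 1-O-acetate 4 (not isolated)
Conditions: AcCl (1.05 equiv), 2,4,6-collidine, CH2Cl2/THF, −40 °C; then BzCl, pyridine, DMAP (cat.), 0 → 20 °C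
Reagents that add atoms: acetyl chloride, CC(=O)Cl; benzoyl chloride, O=C(Cl)c1ccccc1
Why: Kinetically controlled regioselective acylation, in which acetyl chloride/collidine at low temperature acetylates only the primary 1-OH and DMAP-catalysed benzoylation then caps the two secondary hydroxyls; no stereocentre is touched.

**Step 4**
Reactants: 6 acrolein
Product: 7 3-bromoprop-1-enyl acetate (E/Z mixture)
Conditions: AcBr, ZnCl2 (cat.), CH2Cl2, −20 → 20 °C
Reagents that add atoms: acetyl bromide, CC(=O)Br
Why: ZnCl2-catalysed conjugate (1,4-) addition of the acyl bromide to the enal (O-acylation, then bromide attack at C3) gives the γ-bromo enol acetate; the E/Z mixture is used as such because the derived allylmetal equilibrates.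

**Step 5**
Reactants: 5 methyl 1-O-acetyl-3,4-di-O-benzoyl-6-deoxy-6-iodo-D-fructofuranoside; 7 3-bromoprop-1-enyl acetate
Product: 9 (3S,4R,5S,6R)-3-acetoxy-4-(acetoxymethyl)-4-hydroxyocta-1,7-diene-5,6-diyl dibenzoate, via enulose ketone 8 (not isolated)
Conditions: Zn dust (acid-washed), THF/H2O 4:1, sonication, 40 °C; filter; then 7, In powder, THF/H2O, 0 → 20 °C
Reagents that add atoms: none
Why: Proposed new method: Bernet–Vasella reductive fragmentation (zinc inserts into the C–I bond, β-elimination opens the furanoside and the hemiketal loses methanol) unmasks ketone 8, which is then attacked in a Barbier reaction by the γ-acetoxyallylindium formed from 7, an α-acetoxyallyl anion in which the former carbonyl carbon of acrolein is the nucleophile, so that two normally electrophilic carbonyl carbons are joined as C1–C2; the closest known reactions are the zinc-mediated tandem fragmentation–allylation of iodofuranosides and the indium- or zinc-mediated addition of 3-bromopropenyl esters to aldehydes, and by analogy the internally chelated Z-allylindium should react through a chair transition state with the branched C6 arm equatorial (C1–OH/C2–OAc syn, giving 2S) on the Felkin–Anh/Cornforth face of the ketone away from the C6 benzoate (C1–OH/C6–OBz anti, giving 1R).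

**Step 6**
Reactants: 9 (3S,4R,5S,6R)-3-acetoxy-4-(acetoxymethyl)-4-hydroxyocta-1,7-diene-5,6-diyl dibenzoate
Product: 10 [(1R,2S,5R,6S)-2-acetoxy-5,6-bis(benzoyloxy)-1-hydroxycyclohex-3-en-1-yl]methyl acetate (CNP0196993.1)
Conditions: second-generation Grubbs catalyst RuCl2(=CHPh)(H2IMes)(PCy3) (5 mol%), CH2Cl2 (5 mM), 40 °C
Reagents that add atoms: none
Why: Ring-closing olefin metathesis of the octa-1,7-diene closes the cyclohexene at C3=C4 with loss of ethene; esters and the free tertiary alcohol are tolerated and no stereocentre is touched.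

**Compound list**

1 | D-fructose | OCC(=O)[C@@H](O)[C@H](O)[C@H](O)CO | starting material
2 | methyl D-fructofuranoside (α/β mixture) | COC1(CO)O[C@H](CO)[C@@H](O)[C@@H]1O | intermediate
3 | methyl 6-deoxy-6-iodo-D-fructofuranoside (α/β) | COC1(CO)O[C@H](CI)[C@@H](O)[C@@H]1O | intermediate
4 | methyl 1-O-acetyl-6-deoxy-6-iodo-D-fructofuranoside (α/β; not isolated) | COC1(COC(C)=O)O[C@H](CI)[C@@H](O)[C@@H]1O | intermediate
5 | methyl 1-O-acetyl-3,4-di-O-benzoyl-6-deoxy-6-iodo-D-fructofuranoside (α/β) | COC1(COC(C)=O)O[C@H](CI)[C@@H](OC(=O)c2ccccc2)[C@@H]1OC(=O)c1ccccc1 | intermediate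
6 | acrolein | C=CC=O | starting material
7 | 3-bromoprop-1-enyl acetate (E/Z mixture) | CC(=O)OC=CCBr | intermediate
8 | (3R,4S)-6-acetoxy-5-oxohex-1-ene-3,4-diyl dibenzoate (1-O-acetyl-3,4-di-O-benzoyl-5,6-dideoxy-D-threo-hex-5-en-2-ulose; not isolated) | C=C[C@@H](OC(=O)c1ccccc1)[C@H](OC(=O)c1ccccc1)C(=O)COC(C)=O | intermediate
9 | (3S,4R,5S,6R)-3-acetoxy-4-(acetoxymethyl)-4-hydroxyocta-1,7-diene-5,6-diyl dibenzoate | CC(=O)OC[C@@](O)([C@@H](OC(C)=O)C=C)[C@@H](OC(=O)c1ccccc1)[C@H](OC(=O)c1ccccc1)C=C | intermediate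
10 | [(1R,2S,5R,6S)-2-acetoxy-5,6-bis(benzoyloxy)-1-hydroxycyclohex-3-en-1-yl]methyl acetate | CC(=O)OC[C@@]1(O)[C@@H](OC(C)=O)C=C[C@@H](OC(=O)c2ccccc2)[C@@H]1OC(=O)c1ccccc1 | target

**Totals**

Total step count: 6. Longest linear sequence: 5 steps (1 → 2 → 3 → 5 → 9 → 10); step 4 is a one-step side branch.

**Steps most likely to fail, with fallbacks**

Step 5 is the riskiest. Ketone 8 can lose benzoic acid by β-elimination, and the addition must set two stereocentres on a ketone for which there is no direct precedent. The fallback sets out from 5 and returns at 10, closing the ring with an acyl anion instead of by metathesis. Zinc fragmentation alone (Zn dust, THF/H2O, sonication) with isolation of 8 is followed by linear-selective hydroformylation of the vinyl group (Rh(acac)(CO)2, Xantphos, CO/H2 10 bar, toluene, 60 °C). This gives (4R,5S)-7-acetoxy-4,5-bis(benzoyloxy)-6-oxoheptanal F1. An intramolecular crossed benzoin reaction catalysed by an N-heterocyclic carbene (aminoindanol-derived N-pentafluorophenyl triazolium tetrafluoroborate, Et3N, toluene, 20 °C) lets the C2 acyl anion equivalent attack the C1 ketone. The product is [(1S,5R,6S)-5,6-bis(benzoyloxy)-1-hydroxy-2-oxocyclohexyl]methyl acetate F2, with C1 fixed by the choice of catalyst antipode. Dehydrogenation with IBX (DMSO, 65 °C) gives [(1S,5R,6S)-5,6-bis(benzoyloxy)-1-hydroxy-2-oxocyclohex-3-en-1-yl]methyl acetate F3. Hydroxyl-directed reduction with Me4NBH(OAc)3 (MeCN/AcOH, −20 °C) delivers hydride from the face of the tertiary OH and gives [(1R,2S,5R,6S)-5,6-bis(benzoyloxy)-1,2-dihydroxycyclohex-3-en-1-yl]methyl acetate F4. Ac2O/pyridine at 0 °C acetylates only the secondary allylic hydroxyl and gives 10.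

Step 3 is next. The 1-OH is primary but neopentyl-like, so its preference over the two secondary hydroxyls may be modest. The fallback sets out from 3 and returns at 5 by temporary protection. TBSCl/imidazole (DMF, 0 °C) gives methyl 1-O-(tert-butyldimethylsilyl)-6-deoxy-6-iodo-D-fructofuranoside F5. BzCl/pyridine/DMAP gives methyl 3,4-di-O-benzoyl-1-O-(tert-butyldimethylsilyl)-6-deoxy-6-iodo-D-fructofuranoside F6. HF·pyridine (THF, 0 °C; acidic, so no benzoyl migration) gives methyl 3,4-di-O-benzoyl-6-deoxy-6-iodo-D-fructofuranoside F7. Ac2O/pyridine then gives 5.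

Step 2 is third. Over-iodination, or closure of the hydroxy-iodide to a 3,6-anhydro sugar, can erode the yield. The fallback sets out from 2 and returns at 5, introducing iodine only after acylation. TsCl (1.1 equiv, pyridine, −20 °C) gives methyl 6-O-(4-methylbenzenesulfonyl)-D-fructofuranoside F8. The one-pot acetylation/benzoylation of step 3 gives methyl 1-O-acetyl-3,4-di-O-benzoyl-6-O-(4-methylbenzenesulfonyl)-D-fructofuranoside F9. Finkelstein displacement (NaI, butanone, 80 °C) then gives 5.

**Further compounds**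

F1 | step 5 | (4R,5S)-7-acetoxy-4,5-bis(benzoyloxy)-6-oxoheptanal | O=CCC[C@@H](OC(=O)c1ccccc1)[C@H](OC(=O)c1ccccc1)C(=O)COC(C)=O
F2 | step 5 | [(1S,5R,6S)-5,6-bis(benzoyloxy)-1-hydroxy-2-oxocyclohexyl]methyl acetate | CC(=O)OC[C@@]1(O)C(=O)CC[C@@H](OC(=O)c2ccccc2)[C@@H]1OC(=O)c1ccccc1
F3 | step 5 | [(1S,5R,6S)-5,6-bis(benzoyloxy)-1-hydroxy-2-oxocyclohex-3-en-1-yl]methyl acetate | CC(=O)OC[C@@]1(O)C(=O)C=C[C@@H](OC(=O)c2ccccc2)[C@@H]1OC(=O)c1ccccc1
F4 | step 5 | [(1R,2S,5R,6S)-5,6-bis(benzoyloxy)-1,2-dihydroxycyclohex-3-en-1-yl]methyl acetate | CC(=O)OC[C@@]1(O)[C@@H](O)C=C[C@@H](OC(=O)c2ccccc2)[C@@H]1OC(=O)c1ccccc1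
F5 | step 3 | methyl 1-O-(tert-butyldimethylsilyl)-6-deoxy-6-iodo-D-fructofuranoside | COC1(CO[Si](C)(C)C(C)(C)C)O[C@H](CI)[C@@H](O)[C@@H]1O
F6 | step 3 | methyl 3,4-di-O-benzoyl-1-O-(tert-butyldimethylsilyl)-6-deoxy-6-iodo-D-fructofuranoside | COC1(CO[Si](C)(C)C(C)(C)C)O[C@H](CI)[C@@H](OC(=O)c2ccccc2)[C@@H]1OC(=O)c1ccccc1
F7 | step 3 | methyl 3,4-di-O-benzoyl-6-deoxy-6-iodo-D-fructofuranoside | COC1(CO)O[C@H](CI)[C@@H](OC(=O)c2ccccc2)[C@@H]1OC(=O)c1ccccc1
F8 | step 2 | methyl 6-O-(4-methylbenzenesulfonyl)-D-fructofuranoside | COC1(CO)O[C@H](COS(=O)(=O)c2ccc(C)cc2)[C@@H](O)[C@@H]1O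
F9 | step 2 | methyl 1-O-acetyl-3,4-di-O-benzoyl-6-O-(4-methylbenzenesulfonyl)-D-fructofuranoside | COC1(COC(C)=O)O[C@H](COS(=O)(=O)c2ccc(C)cc2)[C@@H](OC(=O)c2ccccc2)[C@@H]1OC(=O)c1ccccc1
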